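If a tank drains through two outlets, the share through each follows the ratio of their time constants, and I read the partner in these flasks that way.

    starting material + partner + free catalyst → free catalyst + target (k1 = 1500 /M²/h, Ea1 = 49.0 kJ/mol)
    second substrate + partner + free catalyst → free catalyst + second product (k2 = 21000 /M²/h, Ea2 = 38.0 kJ/mol)
    free catalyst + impurity → spent catalyst (k3 = 63000 /M/h, Ea3 = 46.0 kJ/mol)
    2 partner → homo dimer (k4 = 1.3 /M/h, Ea4 = 49.0 kJ/mol)
    (constants at 5 °C)

| setting | summer | dusk | noon | midnight |
|---|---|---|---|---|
| starting material | 0.20 M | 0.20 M | 0.20 M | 0.20 M |
| partner | 0.140 M | 0.140 M | 0.140 M | 0.140 M |
| second substrate | 0.0400 M | 0.0400 M | 0.0400 M | 0.0400 M |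
| free catalyst | 0.20 mM | 0.20 mM | 0.20 mM | 0.20 mM |
| impurity | 60 µM | 60 µM | 60 µM | 60 µM |
| temperature | 5 °C | 20 °C | 35 °C | 50 °C |
| time | 40 h | 40 h | 40 h | 40 h |

- for a step with 2 of a species take k times the square, and two of it per event
- the constants hold at 5 °C; other temperatures follow from the activation energies

* the best flask by amount of target, in percent of the starting material charged; "all alike" if 1.5 percentage points covers them all (summer / dusk / noon / midnight / all alike)
* amount of target at the end, in percent of the starting material charged, summer
* amount of target at the end, in percent of the starting material charged, dusk
* amount of target at the end, in percent of the starting material charged, noon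
* amount of target at the end, in percent of the starting material charged, midnight

I began with the poison. In summer, impurity met free catalyst on a time of 0.0794 h, far shorter than the run, and its charge was smaller than the catalyst's. So I took that step as settled and reckoned with the working catalyst, charge minus impurity, 0.140 mM.

The partner was the limiting reagent, with a charge of 0.140 M against 0.240 M of the two substrates together. With the summer constants, its outlet to target had the time constant 23.8 h, and its outlet to homo dimer had the first half-life 2.75 h. I called the first over the second the drain ratio, 8.67. Warming from 5 °C to 50 °C speeds step 1 by a factor of 19 and step 4 by a factor of 19, so I kept the ratio from flask to flask.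

Holding c(starting material) at its charge and draining the partner through these two outlets, I integrated to a target of the charged c(partner) over the ratio, times the natural logarithm of one plus the ratio. That gave a two-outlet yield of 18.3% of the starting material charged. The second substrate draws on the same partner, so I committed to less than that, rising slightly with warmth, because the activation energy of step 2 is smaller than that of step 1, and to no clear winner.

The forecast gave 12.6%, 13.2%, 13.4% and 13.7% from summer to midnight, and for the best flask all alike: “The spread is about 1.1 points, so all alike”. Its figures stood below my two-outlet yield.

The flasks gave 12.6%, 13.4%, 13.6% and 13.8%, and the best flask came out as all alike. Summer held 70.0% of its catalyst free at 40.0 h, which is the 0.140 mM I had carried. Summer's target reached 68.9% of the two-outlet yield. The neighbour of summer, charged with 3.4 × 10⁻⁴ M of free catalyst, had 0.280 mM working, so its drain ratio was 4.33, half of summer's, and its two-outlet yield was 27.0%. The same fraction of that yield is 18.6%, and the neighbour gave 19.4%.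

The rate constants come from no measurement; the result is computed.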